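The route rests on disconnecting the C6–C7 bond of the ten-membered macrolactone. The C6 ketone sits one ethylene bridge (C7–C8) away from the C9 carbinol, so an (E)-vinyl iodide at C7, carried on the C1 ester of (R)-but-3-yn-2-ol, can be added as a vinylchromium to a C6 aldehyde on the C4 arm of the γ-butyrolactone; the cis C3 and C4 arms of that five-membered ring bring the two ends together. One operation forms the C6–C7 bond and closes the ten-membered ring. The precursor is the all-cis C3/C4/C12 butyrolactone carrying the furyl group, a CH2CHO arm and the iodobutenyl acetate arm.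

Key step: step 14

Assumption: the C6 carbinol formed in step 14 is taken as a mixture of epimers and drawn without configuration, because step 15 removes it; ethyl 2-(furan-2-yl)acetate and the THF solution of (1,3-dioxolan-2-ylmethyl)zinc bromide are taken as catalogue items.

Numbering and abbreviations: C1 macrolactone carbonyl, C3/C4 ring-fusion carbons, C6 ketone, C9 methyl carbinol, C12 furyl-bearing carbon; TBS = tert-butyldimethylsilyl; Ar = 5-{(3R)-3-[(tert-butyldimethylsilyl)oxy]butyl}furan-2-yl.

Step 1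
Reactants: 1 ethyl 2-(furan-2-yl)acetate; 2 but-3-en-2-one (methyl vinyl ketone)
Product: 3 ethyl 2-[5-(3-oxobutyl)furan-2-yl]acetate
Conditions: 2 (1.5 equiv), BF3·OEt2 (10 mol %), CH2Cl2, −20 → 0 °C
Reagents that add atoms: none
Why: Lewis acid-catalysed Friedel–Crafts-type Michael addition of a 2-substituted furan to an enone, which takes place at the free C5 α-position and leaves the ester untouched.

Step 2
Reactants: 3 ethyl 2-[5-(3-oxobutyl)furan-2-yl]acetate
Product: 4 ethyl 2-{5-[(3R)-3-hydroxybutyl]furan-2-yl}acetate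
Conditions: (R)-selective NADPH-dependent alcohol dehydrogenase (Lactobacillus kefir type), NADP+ (cat.), MgCl2, i-PrOH (10 % v/v), phosphate buffer pH 7, 30 °C
Reagents that add atoms: none
Why: Enzymatic asymmetric ketone reduction with an (R)-selective dehydrogenase, a class that reduces 4-arylbutan-2-ones to the (R)-carbinols with isopropanol as hydride source, sets the side-chain stereocentre and spares the ester and the furan.

Step 3
Reactants: 4 ethyl 2-{5-[(3R)-3-hydroxybutyl]furan-2-yl}acetate
Product: 5 ethyl 2-Ar-acetate (TBS ether of 4)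
Conditions: TBSCl, imidazole, DMF, rt
Reagents that add atoms: tert-butyldimethylsilyl chloride, CC(C)(C)[Si](C)(C)Cl
Why: Standard silylation of a secondary alcohol, which blocks the hydroxyl for the acylations, the strong base and the triflation that follow.

Step 4
Reactants: 5 ethyl 2-Ar-acetate
Product: 6 2-Ar-acetic acid
Conditions: LiOH·H2O, THF/H2O (3:1), 0 °C → rt; then cold 1 M HCl to pH 3–4
Reagents that add atoms: lithium hydroxide, [Li+].[OH-]
Why: Saponification of an unhindered ethyl ester, under which the secondary silyl ether is stable.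

Step 5
Reactants: 7 (S)-malic acid
Product: 8 dibenzyl (S)-malate
Conditions: BnOH (2.5 equiv), p-TsOH·H2O (5 mol %), toluene, reflux, Dean–Stark trap
Reagents that add atoms: benzyl alcohol, OCc1ccccc1
Why: Fischer esterification with azeotropic removal of water esterifies both carboxyl groups and leaves the hydroxyl and the stereocentre alone; benzyl esters are chosen so that the later Dieckmann step cannot scramble ester groups and the C1 ester is cleaved in the hydrogenation.

Step 6
Reactants: 6 2-Ar-acetic acid; 8 dibenzyl (S)-malate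
Product: 9 dibenzyl (2S)-2-[(2-Ar-acetyl)oxy]butanedioate
Conditions: DCC (1.1 equiv), DMAP (10 mol %), CH2Cl2, 0 °C → rt
Reagents that add atoms: none
Why: Steglich esterification of the malate hydroxyl with the arylacetic acid, the usual entry to the O-acyl α-hydroxy esters from which tetronic acids are made.

Step 7
Reactants: 9 dibenzyl (2S)-2-[(2-Ar-acetyl)oxy]butanedioate
Product: 10 benzyl 2-[(2S)-4-Ar-3-hydroxy-5-oxo-2,5-dihydrofuran-2-yl]acetate (3-aryl tetronic acid)
Conditions: LiHMDS (2.0 equiv), THF, −78 → 0 °C; then cold 1 M HCl to pH 3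
Reagents that add atoms: none
Why: Dieckmann cyclisation in which the enolate of the furylacetate (the most acidic site) attacks the neighbouring α-acyloxy benzyl ester in a 5-exo-trig mode, the known course for O-acyl malates, and the product forms as a stable tetronate anion so that C3 keeps its configuration.

Step 8
Reactants: 10 benzyl 2-[(2S)-4-Ar-3-hydroxy-5-oxo-2,5-dihydrofuran-2-yl]acetate
Product: 11 benzyl 2-[(2S)-4-Ar-5-oxo-3-(trifluoromethylsulfonyloxy)-2,5-dihydrofuran-2-yl]acetate
Conditions: Tf2O (1.1 equiv), i-Pr2NEt (1.3 equiv), CH2Cl2, −78 °C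
Reagents that add atoms: trifluoromethanesulfonic anhydride, O=S(=O)(OS(=O)(=O)C(F)(F)F)C(F)(F)F
Why: O-Sulfonylation of the 3-aryl tetronic acid at the C4 enol oxygen gives the vinylogous acyl triflate, the usual handle for cross-coupling at that carbon.

Step 9
Reactants: 11 benzyl 2-[(2S)-4-Ar-5-oxo-3-(trifluoromethylsulfonyloxy)-2,5-dihydrofuran-2-yl]acetate; 12 (1,3-dioxolan-2-ylmethyl)zinc bromide (0.5 M in THF)
Product: 13 benzyl 2-[(2S)-4-Ar-3-(1,3-dioxolan-2-ylmethyl)-5-oxo-2,5-dihydrofuran-2-yl]acetate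
Conditions: 12 (1.8 equiv), PdCl2(dppf) (5 mol %), THF, rt → 45 °C
Reagents that add atoms: none
Why: Negishi coupling of an enol triflate with an alkylzinc halide installs C5 and the masked C6 aldehyde, the wide-bite-angle ligand favouring reductive elimination over β-elimination and the zinc reagent tolerating lactone, benzyl ester and silyl ether.

Step 10
Reactants: 13 benzyl 2-[(2S)-4-Ar-3-(1,3-dioxolan-2-ylmethyl)-5-oxo-2,5-dihydrofuran-2-yl]acetate
Product: 14 2-[(2S,3S,4S)-4-Ar-3-(1,3-dioxolan-2-ylmethyl)-5-oxooxolan-2-yl]acetic acid (all-cis lactone)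
Conditions: H2 (3 bar), 10 % Pd/C, EtOAc, rt
Reagents that add atoms: none
Why: Heterogeneous syn-hydrogenation of the butenolide from the face opposite to the C3 side chain places H4 and H12 cis to H3 and so sets C4 and C12 (all-cis), the same catalyst cleaves the benzyl ester by hydrogenolysis, and the alkene conjugated to carbonyl and furan should be reduced before the furan ring.

Step 11
Reactants: 15 (R)-but-3-yn-2-ol
Product: 17 (2R,3E)-4-iodobut-3-en-2-ol, via O-zirconated (E)-vinylzirconocene 16 (not isolated)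
Conditions: Cp2Zr(H)Cl (2.3 equiv), THF, 0 °C → rt, dark; then I2 (1.2 equiv), 0 °C
Reagents that add atoms: iodine, II
Why: Hydrozirconation adds Zr–H syn across the terminal alkyne with zirconium at the terminal carbon (the first equivalent is consumed by the hydroxyl), and iodinolysis with retention gives the (E)-vinyl iodide without touching the C9 stereocentre.

Step 12
Reactants: 14 2-[(2S,3S,4S)-4-Ar-3-(1,3-dioxolan-2-ylmethyl)-5-oxooxolan-2-yl]acetic acid; 17 (2R,3E)-4-iodobut-3-en-2-ol
Product: 18 (2R,3E)-4-iodobut-3-en-2-yl 2-[(2S,3S,4S)-4-Ar-3-(1,3-dioxolan-2-ylmethyl)-5-oxooxolan-2-yl]acetate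
Conditions: 17 (1.2 equiv), DCC (1.2 equiv), DMAP (10 mol %), CH2Cl2, 0 °C → rt
Reagents that add atoms: none
Why: Steglich esterification of the C1 acid with the secondary allylic alcohol proceeds at the carboxyl without inversion at C9 and under conditions too weakly basic to epimerise C12.

Step 13
Reactants: 18 (2R,3E)-4-iodobut-3-en-2-yl 2-[(2S,3S,4S)-4-Ar-3-(1,3-dioxolan-2-ylmethyl)-5-oxooxolan-2-yl]acetate
Product: 19 (2R,3E)-4-iodobut-3-en-2-yl 2-[(2S,3S,4S)-4-Ar-5-oxo-3-(2-oxoethyl)oxolan-2-yl]acetate (C6 aldehyde, cyclisation precursor)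
Conditions: PPTS (0.3 equiv), acetone/H2O (9:1), 55 °C
Reagents that add atoms: water, O
Why: Mild acid-catalysed acetal hydrolysis frees the C6 aldehyde, while the secondary silyl ether, the furan, the allylic ester and the vinyl iodide are stable to pyridinium tosylate.

Step 14
Reactants: 19 (2R,3E)-4-iodobut-3-en-2-yl 2-[(2S,3S,4S)-4-Ar-5-oxo-3-(2-oxoethyl)oxolan-2-yl]acetate
Product: 20 macrocyclic (E)-7-en-6-ol (3S,4S,9R,12S; C6 epimers), the bicyclic ten-membered lactone/γ-lactone with the TBS-protected side chain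
Conditions: CrCl2 (10 equiv), NiCl2 (0.1 equiv), degassed DMSO, rt; 19 added by syringe pump to a final 2 mM; aqueous sodium serinate work-up
Reagents that add atoms: none
Why: Nozaki–Hiyama–Kishi reaction: Ni(0), formed from NiCl2 and Cr(II), inserts into the C7–I bond, the vinyl group passes to Cr(III), and the (E)-vinylchromium adds to the C6 aldehyde with retention of alkene geometry. The closest known reaction type is the Ni/Cr-mediated intramolecular vinyl iodide–aldehyde coupling that closes ten-membered lactones from 4-iodobut-3-en-2-yl esters. The ten-membered ring closes by 1,2-addition of C7 to the C6 carbonyl (10-exo-trig), helped by the cis C3/C4 arms of the butyrolactone and by chromium holding the aldehyde oxygen. The new C6 carbinol centre is governed only by the conformation of the closing ring and need not be controlled, because step 15 removes it. The step needs ring closure over oligomerisation and aldehyde-only addition with no erosion at C12 or C9; slow addition at high dilution, the low basicity of organochromium(III) and its selectivity for aldehydes over lactones, esters and the furan should secure this.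

Step 15
Reactants: 20 macrocyclic (E)-7-en-6-ol
Product: 21 macrocyclic (E)-7-en-6-one (TBS ether)
Conditions: Dess–Martin periodinane (1.5 equiv), NaHCO3, CH2Cl2, 0 °C → rt
Reagents that add atoms: none
Why: Dess–Martin oxidation converts both C6 epimers of the allylic alcohol to the same (E)-enone under buffered, non-basic conditions that leave the furan, the silyl ether and C12 alone.

Step 16
Reactants: 21 macrocyclic (E)-7-en-6-one
Product: 22 O-TBS-cordycicadin B (saturated C6 ketone)
Conditions: [(Ph3P)CuH]6 (0.4 equiv), H2O (5 equiv), degassed toluene, rt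
Reagents that add atoms: none
Why: Copper hydride conjugate reduction (Stryker's reagent) delivers hydride to C8 and the copper enolate is protonated by water, which saturates C7–C8 without touching the lactones, the furan or the allylic C9–O bond.

Step 17
Reactants: 22 O-TBS-cordycicadin B
Product: 23 cordycicadin B
Conditions: HF·pyridine, pyridine, THF, 0 °C → rt
Reagents that add atoms: none
Why: Buffered fluoride desilylation removes the silyl ether under weakly acidic conditions that should neither epimerise C12 nor open the lactones.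

Compound list
1 | ethyl 2-(furan-2-yl)acetate | CCOC(=O)Cc1ccco1 | starting material
2 | but-3-en-2-one (methyl vinyl ketone) | CC(=O)C=C | starting material
3 | ethyl 2-[5-(3-oxobutyl)furan-2-yl]acetate | CCOC(=O)Cc1ccc(CCC(C)=O)o1 | intermediate
4 | ethyl 2-{5-[(3R)-3-hydroxybutyl]furan-2-yl}acetate | CCOC(=O)Cc1ccc(CC[C@@H](C)O)o1 | intermediate
5 | ethyl 2-(5-{(3R)-3-[(tert-butyldimethylsilyl)oxy]butyl}furan-2-yl)acetate | CCOC(=O)Cc1ccc(CC[C@@H](C)O[Si](C)(C)C(C)(C)C)o1 | intermediate
6 | 2-(5-{(3R)-3-[(tert-butyldimethylsilyl)oxy]butyl}furan-2-yl)acetic acid | OC(=O)Cc1ccc(CC[C@@H](C)O[Si](C)(C)C(C)(C)C)o1 | intermediate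
7 | (S)-malic acid | OC(=O)C[C@H](O)C(=O)O | starting material
8 | dibenzyl (S)-malate | O=C(OCc1ccccc1)C[C@H](O)C(=O)OCc1ccccc1 | intermediate
9 | dibenzyl (2S)-2-[(2-Ar-acetyl)oxy]butanedioate | O=C(OCc1ccccc1)C[C@H](OC(=O)Cc1ccc(CC[C@@H](C)O[Si](C)(C)C(C)(C)C)o1)C(=O)OCc1ccccc1 | intermediate
10 | benzyl 2-[(2S)-4-Ar-3-hydroxy-5-oxo-2,5-dihydrofuran-2-yl]acetate | O=C(OCc1ccccc1)C[C@@H]1OC(=O)C(=C1O)c1ccc(CC[C@@H](C)O[Si](C)(C)C(C)(C)C)o1 | intermediate
11 | benzyl 2-[(2S)-4-Ar-5-oxo-3-(trifluoromethylsulfonyloxy)-2,5-dihydrofuran-2-yl]acetate | O=C(OCc1ccccc1)C[C@@H]1OC(=O)C(=C1OS(=O)(=O)C(F)(F)F)c1ccc(CC[C@@H](C)O[Si](C)(C)C(C)(C)C)o1 | intermediate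
12 | (1,3-dioxolan-2-ylmethyl)zinc bromide | Br[Zn]CC1OCCO1 | starting material
13 | benzyl 2-[(2S)-4-Ar-3-(1,3-dioxolan-2-ylmethyl)-5-oxo-2,5-dihydrofuran-2-yl]acetate | O=C(OCc1ccccc1)C[C@@H]1OC(=O)C(=C1CC2OCCO2)c1ccc(CC[C@@H](C)O[Si](C)(C)C(C)(C)C)o1 | intermediate
14 | 2-[(2S,3S,4S)-4-Ar-3-(1,3-dioxolan-2-ylmethyl)-5-oxooxolan-2-yl]acetic acid (all-cis) | OC(=O)C[C@@H]1OC(=O)[C@H](c2ccc(CC[C@@H](C)O[Si](C)(C)C(C)(C)C)o2)[C@@H]1CC3OCCO3 | intermediate
15 | (R)-but-3-yn-2-ol | C#C[C@@H](C)O | starting material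
16 | O-zirconated (E)-vinylzirconocene from 15 (Cp drawn as σ-cyclopentadienyl) | C[C@@H](O[Zr](Cl)(C1C=CC=C1)C1C=CC=C1)/C=C/[Zr](Cl)(C1C=CC=C1)C1C=CC=C1 | intermediate
17 | (2R,3E)-4-iodobut-3-en-2-ol | C[C@@H](O)/C=C/I | intermediate
18 | (2R,3E)-4-iodobut-3-en-2-yl 2-[(2S,3S,4S)-4-Ar-3-(1,3-dioxolan-2-ylmethyl)-5-oxooxolan-2-yl]acetate | I/C=C/[C@@H](C)OC(=O)C[C@@H]1OC(=O)[C@H](c2ccc(CC[C@@H](C)O[Si](C)(C)C(C)(C)C)o2)[C@@H]1CC3OCCO3 | intermediate
19 | (2R,3E)-4-iodobut-3-en-2-yl 2-[(2S,3S,4S)-4-Ar-5-oxo-3-(2-oxoethyl)oxolan-2-yl]acetate | I/C=C/[C@@H](C)OC(=O)C[C@@H]1OC(=O)[C@H](c2ccc(CC[C@@H](C)O[Si](C)(C)C(C)(C)C)o2)[C@@H]1CC=O | intermediate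
20 | macrocyclic (E)-7-en-6-ol, TBS ether (3S,4S,9R,12S; C6 epimers) | C[C@@H]1/C=C/C(O)C[C@@H]2[C@H](CC(=O)O1)OC(=O)[C@@H]2c1ccc(CC[C@@H](C)O[Si](C)(C)C(C)(C)C)o1 | intermediate
21 | macrocyclic (E)-7-en-6-one, TBS ether | C[C@@H]1/C=C/C(=O)C[C@@H]2[C@H](CC(=O)O1)OC(=O)[C@@H]2c1ccc(CC[C@@H](C)O[Si](C)(C)C(C)(C)C)o1 | intermediate
22 | O-TBS-cordycicadin B | C[C@@H]1CCC(=O)C[C@@H]2[C@H](CC(=O)O1)OC(=O)[C@@H]2c1ccc(CC[C@@H](C)O[Si](C)(C)C(C)(C)C)o1 | intermediate
23 | cordycicadin B | C[C@@H]1CCC(=O)C[C@@H]2[C@H](CC(=O)O1)OC(=O)[C@@H]2c1ccc(CC[C@@H](C)O)o1 | target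

Total step count: 17. Longest linear sequence: 15 steps (steps 1–4, 6–10, 12–17).

Steps most likely to fail

Step 14 (macrocyclisation). Intermolecular coupling to oligomers may outrun ring closure, or the C7–I bond may be reduced before addition. The fallback closes the ring at C7=C8 by olefin metathesis instead. It sets out from acid 14, which is esterified (DCC, DMAP) with commercial (R)-but-3-en-2-ol to give the butenyl ester acetal F1. PPTS in wet acetone frees the aldehyde F2. An intermolecular Ni/Cr-mediated addition of vinyl bromide gives the C6 vinyl carbinol F3. A second-generation ruthenium carbene in dilute CH2Cl2 at reflux then closes the ten-membered ring with loss of ethylene. The E-olefin is 20 itself; any Z-olefin, the (Z)-allylic alcohol F4, is oxidised with Dess–Martin periodinane to the (Z)-enone F5 and reduced with Stryker's reagent. The route is therefore rejoined at 20 or, at the latest, at 22.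

Step 10 (hydrogenation). The furan ring may be partly saturated, the tetrasubstituted alkene may take up hydrogen slowly, the double bond may migrate on the metal and erode C3, or facial selectivity may be incomplete. The fallback replaces surface hydrogenation by a homogeneous conjugate reduction. From butenolide 13, ligated copper hydride (Cu(OAc)2, 1,2-bis(diphenylphosphino)benzene, tetramethyldisiloxane, t-BuOH, toluene) should add hydride to C4 anti to the C3 arm. The enolate is then protonated at C12 from the same open face, giving the all-cis benzyl ester F6 with the furan untouched. Brief hydrogenolysis (H2, 1 atm, Pd/C, EtOAc) frees the acid and returns to 14.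

Step 9 (cross-coupling). β-Hydride or β-alkoxide elimination from the alkylpalladium intermediate may give reduced butenolide in place of the coupled product. The fallback abandons palladium for an addition–elimination. From triflate 11, the magnesium cuprate made from commercial (1,3-dioxolan-2-ylmethyl)magnesium bromide and CuBr·SMe2 (THF, −78 °C) adds to C4 of the vinylogous acyl triflate and expels triflate. This gives butenolide 13 directly, so no further compound arises (F0).

Further compounds
F1 | step 14 | (2R)-but-3-en-2-yl 2-[(2S,3S,4S)-4-Ar-3-(1,3-dioxolan-2-ylmethyl)-5-oxooxolan-2-yl]acetate | C=C[C@@H](C)OC(=O)C[C@@H]1OC(=O)[C@H](c2ccc(CC[C@@H](C)O[Si](C)(C)C(C)(C)C)o2)[C@@H]1CC3OCCO3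
F2 | step 14 | (2R)-but-3-en-2-yl 2-[(2S,3S,4S)-4-Ar-5-oxo-3-(2-oxoethyl)oxolan-2-yl]acetate | C=C[C@@H](C)OC(=O)C[C@@H]1OC(=O)[C@H](c2ccc(CC[C@@H](C)O[Si](C)(C)C(C)(C)C)o2)[C@@H]1CC=O
F3 | step 14 | (2R)-but-3-en-2-yl 2-[(2S,3S,4S)-4-Ar-3-(2-hydroxybut-3-en-1-yl)-5-oxooxolan-2-yl]acetate (C6 epimers) | C=C[C@@H](C)OC(=O)C[C@@H]1OC(=O)[C@H](c2ccc(CC[C@@H](C)O[Si](C)(C)C(C)(C)C)o2)[C@@H]1CC(O)C=C
F4 | step 14 | macrocyclic (Z)-7-en-6-ol, TBS ether (C6 epimers) | C[C@@H]1/C=C\C(O)C[C@@H]2[C@H](CC(=O)O1)OC(=O)[C@@H]2c1ccc(CC[C@@H](C)O[Si](C)(C)C(C)(C)C)o1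
F5 | step 14 | macrocyclic (Z)-7-en-6-one, TBS ether | C[C@@H]1/C=C\C(=O)C[C@@H]2[C@H](CC(=O)O1)OC(=O)[C@@H]2c1ccc(CC[C@@H](C)O[Si](C)(C)C(C)(C)C)o1
F6 | step 10 | benzyl 2-[(2S,3S,4S)-4-Ar-3-(1,3-dioxolan-2-ylmethyl)-5-oxooxolan-2-yl]acetate | O=C(OCc1ccccc1)C[C@@H]1OC(=O)[C@H](c2ccc(CC[C@@H](C)O[Si](C)(C)C(C)(C)C)o2)[C@@H]1CC3OCCO3
F0 | step 9 | none | none
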